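**Plan**

1. Retrosynthesis (shikimate numbering: C1 = ester carbon, C2 = olefinic CH, C3–C5 = O-bearing carbons, C6 = CH2): cut the O4–acyl and O3–acetyl bonds, then C2–H (from an enol triflate), then both ring bonds of C1 (C1–C2 and C1–C6). This takes out C1 with its CO2Me as methyl diazoacetate and leaves a cyclopentanone; last come the O5–acyl bond and the C5–O bond.
2. Enabling feature: in the cyclohexene, the ester-bearing C1 lies between the unsubstituted C6H2 and the olefinic C2H, next to the contiguous oxygenated triad C3–C4–C5. C1 is therefore a one-carbon insert and C2 the latent ketone of a 2,3,4-trioxygenated cyclopentanone.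
3. Forward: purchased cis-fused cyclopentenone–dioxolane 1 → trans β-hydroxylation and O5 ester → one-carbon enlargement of the five-membered carbocycle to the six-membered β-keto ester → enol triflate → enoate → dioxolane removed → acetate on the pseudo-axial O3 via an orthoester → last ester on O4.
4. Stereochemistry: C3 and C4 come from enone 1, C5 from anti attack on its convex face, and both side-chain centres from acids 4 and 14. The ring enlargement moves a CH2 and touches no stereocentre.

Key step: step 4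

Remark: enone 1 and the enantiopure acids 4 and 14 are assumed to be purchasable as such; methyl diazoacetate 7 is made fresh (step 3) and handled only in solution.

Step 1
Reactants: 1 (3aS,6aS)-2,2-dimethyl-3a,6a-dihydro-4H-cyclopenta[d][1,3]dioxol-4-one
Product: 3 (3aS,6R,6aS)-6-hydroxy-2,2-dimethyltetrahydro-4H-cyclopenta[d][1,3]dioxol-4-one, via β-boryl ketone 2 (not isolated)
Conditions: B2pin2, CuCl (5 mol%), Xantphos (5 mol%), NaOtBu (10 mol%), MeOH (2 equiv), THF, rt; then NaBO3·4H2O, THF/H2O, 0 °C → rt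
Reagents that add atoms: bis(pinacolato)diboron, CC1(C)OB(OC1(C)C)B1OC(C)(C)C(C)(C)O1 (boryl group of 2); sodium perborate, [Na+].[O-]OB=O (hydroxyl oxygen of 3)
Why: Copper-catalysed conjugate borylation should deliver boron to the enone β-carbon on the convex face anti to the cis-fused dioxolane, and C–B oxidation with retention should then give the trans β-hydroxy ketone (β-borylation/oxidation as a formal anti oxa-Michael addition).

Step 2
Reactants: 3 (3aS,6R,6aS)-6-hydroxy-2,2-dimethyltetrahydro-4H-cyclopenta[d][1,3]dioxol-4-one; 4 (3S)-3-methylpentanoic acid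
Product: 5 (3aS,4R,6aS)-2,2-dimethyl-6-oxotetrahydro-4H-cyclopenta[d][1,3]dioxol-4-yl (3S)-3-methylpentanoate
Conditions: DIC, DMAP (5 mol%), CH2Cl2, −20 → 0 °C
Reagents that add atoms: none
Why: Steglich esterification acylates the secondary alcohol with retention at carbon, and the acid-buffered, cold medium should hold back E1cB loss of the new β-acyloxy group.

Step 3
Reactants: 6 glycine methyl ester hydrochloride
Product: 7 methyl diazoacetate
Conditions: NaNO2, H2O/CH2Cl2, cat. H2SO4, −5 → 0 °C; organic layer washed (aq. NaHCO3), dried and used as a solution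
Reagents that add atoms: sodium nitrite, [Na+].[O-]N=O
Why: Diazotisation of the primary α-amino ester followed by loss of the α-proton gives the acceptor-stabilised diazo compound (standard preparation of alkyl diazoacetates).

Step 4
Reactants: 5 (3aS,4R,6aS)-2,2-dimethyl-6-oxotetrahydro-4H-cyclopenta[d][1,3]dioxol-4-yl (3S)-3-methylpentanoate; 7 methyl diazoacetate
Product: 8 methyl (3aS,7R,7aS)-2,2-dimethyl-7-{[(3S)-3-methylpentanoyl]oxy}-4-oxohexahydro-1,3-benzodioxole-5-carboxylate (C5 epimers/enol tautomer)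
Conditions: 7 (1.5 equiv), BF3·OEt2 (1.2 equiv), CH2Cl2, −78 → 0 °C
Reagents that add atoms: none
Why: BF3 activates the ketone of 5, the nucleophilic diazo carbon of 7 adds to C=O from the convex face, and the resulting β-oxido alkyldiazonium collapses by 1,2-shift of a ring C–C bond with loss of N2, which inserts the CO2Me-bearing carbon between the former carbonyl carbon and its CH2 neighbour. The closest known reaction type is the Lewis-acid-promoted ring homologation of cycloalkanones with alkyl diazoacetates (Tiffeneau–Demjanov-type ring expansion). No ring is closed by cyclisation: the six-membered carbocycle arises from the cyclopentanone by one-carbon ring enlargement through the 1,2-alkyl shift, and the dioxolane rides along unchanged. The only new stereocentre, the carbon bearing CO2Me, is uncontrolled and irrelevant because 8 is an enolised β-keto ester and this carbon becomes sp2 in step 5; the three oxygenated stereocentres are untouched since the migrating carbon is the non-stereogenic CH2. The step needs migration of the CH2 rather than of the O-bearing CH, which the inductive deactivation of the α-alkoxy carbon as a migrating group should secure. It also needs chemoselectivity over β-elimination of the carboxylate and acetal cleavage, which the non-basic medium and low temperature should provide, while enolisation of the product towards the ester should stop a second insertion.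

Step 5
Reactants: 8 methyl (3aS,7R,7aS)-2,2-dimethyl-7-{[(3S)-3-methylpentanoyl]oxy}-4-oxohexahydro-1,3-benzodioxole-5-carboxylate
Product: 9 methyl (3aS,7R,7aS)-2,2-dimethyl-7-{[(3S)-3-methylpentanoyl]oxy}-4-{[(trifluoromethyl)sulfonyl]oxy}-3a,6,7,7a-tetrahydro-1,3-benzodioxole-5-carboxylate
Conditions: NaH (1.05 equiv), Et2O, 0 °C; then Tf2O (1.1 equiv), −78 → 0 °C
Reagents that add atoms: triflic anhydride, O=S(=O)(OS(=O)(=O)C(F)(F)F)C(F)(F)F
Why: O-sulfonylation of the sodium enolate of the β-keto ester gives the vinyl triflate of the only conjugated enol (C1=C2), which fixes the position of the later double bond (enol triflate formation).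

Step 6
Reactants: 9 methyl (3aS,7R,7aS)-2,2-dimethyl-7-{[(3S)-3-methylpentanoyl]oxy}-4-{[(trifluoromethyl)sulfonyl]oxy}-3a,6,7,7a-tetrahydro-1,3-benzodioxole-5-carboxylate
Product: 10 methyl (3aR,7R,7aS)-2,2-dimethyl-7-{[(3S)-3-methylpentanoyl]oxy}-3a,6,7,7a-tetrahydro-1,3-benzodioxole-5-carboxylate
Conditions: Pd(OAc)2 (5 mol%), PPh3 (10 mol%), HCO2H, Et3N, DMF, 60 °C
Reagents that add atoms: none
Why: Oxidative addition of Pd(0) into the vinyl C–OTf bond, formate exchange, decarboxylation and C–H reductive elimination should replace OTf by H without touching the enoate or the esters (palladium-catalysed formate reduction of an enol triflate).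

Step 7
Reactants: 10 methyl (3aR,7R,7aS)-2,2-dimethyl-7-{[(3S)-3-methylpentanoyl]oxy}-3a,6,7,7a-tetrahydro-1,3-benzodioxole-5-carboxylate
Product: 11 methyl (3R,4R,5R)-3,4-dihydroxy-5-{[(3S)-3-methylpentanoyl]oxy}cyclohex-1-ene-1-carboxylate
Conditions: TFA/H2O (4:1), CH2Cl2, 0 °C
Reagents that add atoms: none
Why: Acid hydrolysis of the isopropylidene acetal should free the cis-3,4-diol while the esters survive the cold, brief acid exposure (acetonide cleavage).

Step 8
Reactants: 11 methyl (3R,4R,5R)-3,4-dihydroxy-5-{[(3S)-3-methylpentanoyl]oxy}cyclohex-1-ene-1-carboxylate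
Product: 13 methyl (3R,4S,5R)-3-acetoxy-4-hydroxy-5-{[(3S)-3-methylpentanoyl]oxy}cyclohex-1-ene-1-carboxylate, via cyclic orthoacetate 12 (not isolated)
Conditions: MeC(OMe)3 (3 equiv), PPTS (5 mol%), CH2Cl2, rt; then 80% aq. AcOH, 0 °C → rt
Reagents that add atoms: trimethyl orthoacetate, CC(OC)(OC)OC; water, O
Why: Acetal exchange should give the 3,4-cyclic orthoacetate, whose acid hydrolysis through the hemi-orthoester opens under stereoelectronic control to the ester on the pseudo-axial O3 and the free equatorial 4-OH (orthoester-mediated monoacylation of a cis-diol, axial-ester rule).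

Step 9
Reactants: 13 methyl (3R,4S,5R)-3-acetoxy-4-hydroxy-5-{[(3S)-3-methylpentanoyl]oxy}cyclohex-1-ene-1-carboxylate; 14 (2R)-2-methylbutanoic acid
Product: 15 methyl (3R,4S,5R)-3-acetoxy-4-{[(2R)-2-methylbutanoyl]oxy}-5-{[(3S)-3-methylpentanoyl]oxy}cyclohex-1-ene-1-carboxylate
Conditions: DIC, DMAP (5 mol%), CH2Cl2, 0 °C
Reagents that add atoms: none
Why: Steglich esterification of the remaining 4-OH under near-neutral, cold conditions is chosen so that neither acetyl migration nor epimerisation of the α-stereocentre of the acid should compete.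

**Compound list**

1 | (3aS,6aS)-2,2-dimethyl-3a,6a-dihydro-4H-cyclopenta[d][1,3]dioxol-4-one | O=C1[C@H]2OC(C)(C)O[C@H]2C=C1 | starting material
2 | (3aS,6R,6aS)-2,2-dimethyl-6-(4,4,5,5-tetramethyl-1,3,2-dioxaborolan-2-yl)tetrahydro-4H-cyclopenta[d][1,3]dioxol-4-one (boryl group trans to the dioxolane) | O=C1[C@H]2OC(C)(C)O[C@H]2[C@H](B3OC(C)(C)C(C)(C)O3)C1 | intermediate
3 | (3aS,6R,6aS)-6-hydroxy-2,2-dimethyltetrahydro-4H-cyclopenta[d][1,3]dioxol-4-one | O=C1[C@H]2OC(C)(C)O[C@H]2[C@H](O)C1 | intermediate
4 | (3S)-3-methylpentanoic acid | CC[C@H](C)CC(=O)O | starting material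
5 | (3aS,4R,6aS)-2,2-dimethyl-6-oxotetrahydro-4H-cyclopenta[d][1,3]dioxol-4-yl (3S)-3-methylpentanoate | O=C1[C@H]2OC(C)(C)O[C@H]2[C@H](OC(=O)C[C@@H](C)CC)C1 | intermediate
6 | glycine methyl ester hydrochloride | COC(=O)C[NH3+].[Cl-] | starting material
7 | methyl diazoacetate | COC(=O)C=[N+]=[N-] | intermediate
8 | methyl (3aS,7R,7aS)-2,2-dimethyl-7-{[(3S)-3-methylpentanoyl]oxy}-4-oxohexahydro-1,3-benzodioxole-5-carboxylate (C5 epimers/enol tautomer) | COC(=O)C1C(=O)[C@H]2OC(C)(C)O[C@H]2[C@H](OC(=O)C[C@@H](C)CC)C1 | intermediate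
9 | methyl (3aS,7R,7aS)-2,2-dimethyl-7-{[(3S)-3-methylpentanoyl]oxy}-4-{[(trifluoromethyl)sulfonyl]oxy}-3a,6,7,7a-tetrahydro-1,3-benzodioxole-5-carboxylate | COC(=O)C1=C(OS(=O)(=O)C(F)(F)F)[C@H]2OC(C)(C)O[C@H]2[C@H](OC(=O)C[C@@H](C)CC)C1 | intermediate
10 | methyl (3aR,7R,7aS)-2,2-dimethyl-7-{[(3S)-3-methylpentanoyl]oxy}-3a,6,7,7a-tetrahydro-1,3-benzodioxole-5-carboxylate | COC(=O)C1=C[C@H]2OC(C)(C)O[C@H]2[C@H](OC(=O)C[C@@H](C)CC)C1 | intermediate
11 | methyl (3R,4R,5R)-3,4-dihydroxy-5-{[(3S)-3-methylpentanoyl]oxy}cyclohex-1-ene-1-carboxylate | COC(=O)C1=C[C@@H](O)[C@@H](O)[C@H](OC(=O)C[C@@H](C)CC)C1 | intermediate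
12 | methyl (3aR,7R,7aS)-2-methoxy-2-methyl-7-{[(3S)-3-methylpentanoyl]oxy}-3a,6,7,7a-tetrahydro-1,3-benzodioxole-5-carboxylate (C2 epimers) | COC(=O)C1=C[C@H]2OC(C)(OC)O[C@H]2[C@H](OC(=O)C[C@@H](C)CC)C1 | intermediate
13 | methyl (3R,4S,5R)-3-acetoxy-4-hydroxy-5-{[(3S)-3-methylpentanoyl]oxy}cyclohex-1-ene-1-carboxylate | COC(=O)C1=C[C@@H](OC(C)=O)[C@@H](O)[C@H](OC(=O)C[C@@H](C)CC)C1 | intermediate
14 | (2R)-2-methylbutanoic acid | CC[C@@H](C)C(=O)O | starting material
15 | methyl (3R,4S,5R)-3-acetoxy-4-{[(2R)-2-methylbutanoyl]oxy}-5-{[(3S)-3-methylpentanoyl]oxy}cyclohex-1-ene-1-carboxylate | CC[C@H](C)CC(=O)O[C@@H]1CC(C(=O)OC)=C[C@@H](OC(C)=O)[C@H]1OC(=O)[C@H](C)CC | target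

**Step count**

Total steps: 9. Longest linear sequence: 8 (steps 1, 2, 4, 5, 6, 7, 8, 9); step 3 is a one-step branch.

**Steps most likely to fail**

Step 4. The oxygen-bearing ring carbon may migrate in competition with the CH2, or the Lewis acid may trigger β-elimination of the carboxylate or opening of the acetal before the diazo ester has added. The fallback sets out from 5 and comes back at 8, separating addition from migration and using no Lewis acid. Deprotonation of 7 with LDA (THF, −78 °C) gives methyl lithiodiazoacetate F1, which should add to the ketone of 5 within minutes at −78 °C (AcOH quench) to give the tertiary α-diazo-β-hydroxy ester methyl 2-diazo-2-[(3aS,6R,6aS)-4-hydroxy-2,2-dimethyl-6-{[(3S)-3-methylpentanoyl]oxy}tetrahydro-4H-cyclopenta[d][1,3]dioxol-4-yl]acetate F2. Rh2(OAc)4 (1 mol%) in CH2Cl2 at rt should then form the rhodium carbenoid, whose 1,2-shift of the ring CH2 to the carbene carbon gives 8.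

Step 8. The hemi-orthoester may collapse with poor regiocontrol, or the acetyl group may migrate from O3 to O4 during hydrolysis and work-up. The fallback sets out from 11 and comes back at 13. Lipase-catalysed transesterification (immobilised Candida antarctica lipase B, vinyl acetate, MTBE, 30 °C) transfers acetyl at neutral pH without migration. It should select the less encumbered allylic 3-OH, whose carbinol carbon is flanked by an sp2 CH, over the 4-OH set between two substituted carbons; this selectivity is an expectation that would need a short lipase screen. This fallback makes no new compound (F0).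

Step 2. Acyl transfer may be overtaken by base-induced E1cB loss of the oxygen substituent β to the ketone, returning enone 1; the same lability may show under BF3 in step 4. The fallback sets out from 3 and comes back at 10, bringing in the acyl group only after the ketone is gone.
- Silylation (TBSCl, imidazole, DMF) gives the silyl ether (3aS,6R,6aR)-6-{[tert-butyl(dimethyl)silyl]oxy}-2,2-dimethyltetrahydro-4H-cyclopenta[d][1,3]dioxol-4-one F3.
- Ring expansion with 7 and BF3·OEt2 as in step 4 gives methyl (3aS,7R,7aR)-7-{[tert-butyl(dimethyl)silyl]oxy}-2,2-dimethyl-4-oxohexahydro-1,3-benzodioxole-5-carboxylate F4.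
- NaH/Tf2O gives methyl (3aS,7R,7aR)-7-{[tert-butyl(dimethyl)silyl]oxy}-2,2-dimethyl-4-{[(trifluoromethyl)sulfonyl]oxy}-3a,6,7,7a-tetrahydro-1,3-benzodioxole-5-carboxylate F5.
- Palladium/formate reduction gives methyl (3aR,7R,7aR)-7-{[tert-butyl(dimethyl)silyl]oxy}-2,2-dimethyl-3a,6,7,7a-tetrahydro-1,3-benzodioxole-5-carboxylate F6.
- HF·pyridine (THF, 0 °C) frees methyl (3aR,7R,7aS)-7-hydroxy-2,2-dimethyl-3a,6,7,7a-tetrahydro-1,3-benzodioxole-5-carboxylate F7, which has no carbonyl β to the carbinol and is esterified with 4 (DIC, DMAP cat., CH2Cl2) to give 10.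

**Further compounds**

F1 | step 4 | methyl lithiodiazoacetate | [Li]C(=[N+]=[N-])C(=O)OC
F2 | step 4 | methyl 2-diazo-2-[(3aS,6R,6aS)-4-hydroxy-2,2-dimethyl-6-{[(3S)-3-methylpentanoyl]oxy}tetrahydro-4H-cyclopenta[d][1,3]dioxol-4-yl]acetate (either C4 epimer) | COC(=O)C(=[N+]=[N-])C1(O)[C@H]2OC(C)(C)O[C@H]2[C@H](OC(=O)C[C@@H](C)CC)C1
F0 | step 8 | none | none
F3 | step 2 | (3aS,6R,6aR)-6-{[tert-butyl(dimethyl)silyl]oxy}-2,2-dimethyltetrahydro-4H-cyclopenta[d][1,3]dioxol-4-one | O=C1[C@H]2OC(C)(C)O[C@H]2[C@H](O[Si](C)(C)C(C)(C)C)C1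
F4 | step 2 | methyl (3aS,7R,7aR)-7-{[tert-butyl(dimethyl)silyl]oxy}-2,2-dimethyl-4-oxohexahydro-1,3-benzodioxole-5-carboxylate (C5 epimers/enol tautomer) | COC(=O)C1C(=O)[C@H]2OC(C)(C)O[C@H]2[C@H](O[Si](C)(C)C(C)(C)C)C1
F5 | step 2 | methyl (3aS,7R,7aR)-7-{[tert-butyl(dimethyl)silyl]oxy}-2,2-dimethyl-4-{[(trifluoromethyl)sulfonyl]oxy}-3a,6,7,7a-tetrahydro-1,3-benzodioxole-5-carboxylate | COC(=O)C1=C(OS(=O)(=O)C(F)(F)F)[C@H]2OC(C)(C)O[C@H]2[C@H](O[Si](C)(C)C(C)(C)C)C1
F6 | step 2 | methyl (3aR,7R,7aR)-7-{[tert-butyl(dimethyl)silyl]oxy}-2,2-dimethyl-3a,6,7,7a-tetrahydro-1,3-benzodioxole-5-carboxylate | COC(=O)C1=C[C@H]2OC(C)(C)O[C@H]2[C@H](O[Si](C)(C)C(C)(C)C)C1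
F7 | step 2 | methyl (3aR,7R,7aS)-7-hydroxy-2,2-dimethyl-3a,6,7,7a-tetrahydro-1,3-benzodioxole-5-carboxylate (methyl 3,4-O-isopropylidene shikimate) | COC(=O)C1=C[C@H]2OC(C)(C)O[C@H]2[C@H](O)C1
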